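**The charge.** Of the substrate charged, the limiting reagent, the readings show the part standing as target, so my ledger has that entry and a remainder.

| setting | zeta | epsilon | flask |
|---|---|---|---|
| substrate | 0.050 M | 0.050 M | 0.050 M |
| partner | 0.20 M | 0.20 M | 0.200 M |
| protic impurity | 3.4 mM | 7.5 mM | 5.00 mM |
| remark | run made earlier | run made earlier |  |
| time |  |  | 50 h |

| run | time / h | target / % |
|---|---|---|
| zeta | 1.50 | 12 |
| zeta | 3.00 | 19 |
| zeta | 8.00 | 20 |
| zeta | 15.0 | 14 |
| zeta | 30.0 | 9 |
| zeta | 60.0 | 0 |
| epsilon | 1.50 | 11 |
| epsilon | 3.00 | 15 |
| epsilon | 8.00 | 19 |
| epsilon | 15.0 | 16 |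
| epsilon | 30.0 | 6 |
| epsilon | 60.0 | 0 |

(readings scatter by 1.5 percentage points)



- the best time, 50 h at the latest, for target
- the amount of target, in percent of the substrate charged, at that time

**Pooling runs.** The impurity charged is far smaller than the partner, so I average the runs and take the flask's 5.00 mM, which lies between theirs, as the same curve.

**Late entry.** The averaged target readings fall from 15.0% at 15.0 h to 7.50% at 30.0 h, a decline read as 0.0462 h⁻¹. Run back to the start, that line reaches 30.0%. I call this the capture, my reading of the share of the charged substrate that passes through target. The remaining 70.0% is a ledger entry I cannot read.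

**Early entry.** The 11.5% at 1.50 h then requires a rise of 0.399 h⁻¹. Joining the ends, capture × (exp(−decline × time) − exp(−rise × time)), I commit to a peak at 6.11 h with 20.0%.

**The forecast.** The forecast gives 5.5 h and 20.5%, and warns that the “peak time is poorly fixed because no readings fall” between 3.00 h and 8.00 h. My time is later and my height lower.

**The flask.** The flask peaks at 6.68 h with 19.5%.

    substrate + partner ⇌ target (K = 7.90 M⁻¹, k = 0.490 M⁻¹ h⁻¹)
    substrate → side product (k = 0.210 h⁻¹)
    partner → decomposed reagent (k = 0.0400 h⁻¹)
    partner + protic impurity → quenched reagent (k = 7.20 M⁻¹ h⁻¹)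

**What ran.** In the flask, until 6.68 h, substrate fell to 17.4% by both routes, leaving 19.5% target and 63.1% side product, and 64.8% of the capture stood at the peak. Afterwards, with substrate at 2.94% and partner at 35.7% of its charge by 25.0 h, target returned through substrate to side product, 2.39% standing at 50.0 h. The target step takes partner and the side step does not, so for the neighbour flask with 0.34 M of partner I scale the odds capture/(1 − capture), a selectivity factor, and get a capture of 42.1%. With the same 64.8% that predicts 27.3%, and that neighbour flask reaches 29.7%.

The readings come from a simulation for substances that don't exist; scatter was added.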